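**Strategy.** The route rests on disconnecting the C7–C11 bond of the cis-fused γ-lactone on ring B (C5–C6–C7–C8–C9–C10). A bromoacetal tied to the C6 oxygen of a ring B allylic alcohol delivers a C11 radical to C7 of the C7=C8 alkene; because C5 is quaternary and the tether holds only two atoms, one 5-exo closure forms the C7–C11 bond, the five-membered ring and the cis C6/C7 junction in a single operation. The precursor is a carvone-derived bicyclo[2.2.2]octenone carrying ring B as a cyclohexenol mixed bromoacetal and the C2′ acetyl masked as a dioxolane; oxidation, cross-coupling and C11 equilibration finish the target.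

Key step: step 20

Numbering used from the bicyclic stage on: bridgeheads C2 (CH) and C5 (quaternary); ketone bridge C1(=O)–C10 (C14 = methyl on C10); alkene bridge C3=C4 (C15 = methyl on C4); third bridge C1′H2–C2′H (C1′ on C5, C2′ on C2; C3′ = side-chain carbon on C2′); ring B = C5–C6–C7–C8–C9–C10; lactone C6–O–C12(=O)–C11(C13)–C7. Monocyclic compounds carry the locants of their systematic names. PMB = 4-methoxybenzyl.

Remark on the chemistry: (R)-carvone leads to the target series only because its carbonyl is transposed while the C6 carbon is attached (steps 4 and 5); attaching that carbon to C3 of carvone without transposition would give the enantiomeric series.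

Remark on the chemistry: C11 is assumed to emerge from the cyclisation as an epimer mixture and is fixed in the last step, so the cyclisation product and its successors are written without a descriptor at C11. The kinetic bicycloannulation is assumed to place the C4 ester syn to the ketone bridge, as is usual for this reaction.

Step 1
Reactants: 1 (R)-carvone
Product: 3 (5R)-5-acetyl-2-methylcyclohex-2-en-1-one, via isopropenyl ozonide 2 (not isolated)
Conditions: O3, CH2Cl2, −78 °C; then PPh3, −78 °C to rt
Reagents that add atoms: ozone, [O-][O+]=O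
Why: Ozonolysis with reductive work-up should cleave the electron-rich 1,1-disubstituted alkene well before the electron-poor enone alkene and leaves the lone stereocentre untouched.

Step 2
Reactants: 3 (5R)-5-acetyl-2-methylcyclohex-2-en-1-one
Product: 4 (5R)-2-methyl-5-(2-methyl-1,3-dioxolan-2-yl)cyclohex-2-en-1-one
Conditions: Me3SiOCH2CH2OSiMe3, Me3SiOTf (cat.), CH2Cl2, −78 °C
Reagents that add atoms: 1,2-bis(trimethylsilyloxy)ethane, C[Si](C)(C)OCCO[Si](C)(C)C
Why: Noyori ketalisation should mask the saturated acetyl carbonyl while the conjugated ring carbonyl stays free, and the aprotic cold conditions avoid enolisation at C5 next to the acetyl group.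

Step 3
Reactants: 5 (tributylstannyl)methanol; 6 4-methoxybenzyl chloride
Product: 7 tributyl{[(4-methoxybenzyl)oxy]methyl}stannane
Conditions: NaH, Bu4NI (cat.), THF/DMF, 0 °C to rt
Reagents that add atoms: none
Why: Williamson etherification of the primary alkoxide with the activated benzylic chloride should give the precursor of the hydroxymethyl anion equivalent.

Step 4
Reactants: 7 tributyl{[(4-methoxybenzyl)oxy]methyl}stannane; 4 (5R)-2-methyl-5-(2-methyl-1,3-dioxolan-2-yl)cyclohex-2-en-1-one
Product: 9 (5R)-1-{[(4-methoxybenzyl)oxy]methyl}-2-methyl-5-(2-methyl-1,3-dioxolan-2-yl)cyclohex-2-en-1-ol (both C1 epimers), via alkoxymethyllithium 8 (not isolated)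
Conditions: n-BuLi, THF, −78 °C; then 4, −78 °C; then H2O
Reagents that add atoms: none
Why: Tin–lithium exchange should give a hard α-alkoxymethyllithium that adds 1,2 to the enone carbonyl and so attaches the future C6; the new carbinol centre is erased in the next step.

Step 5
Reactants: 9 (5R)-1-{[(4-methoxybenzyl)oxy]methyl}-2-methyl-5-(2-methyl-1,3-dioxolan-2-yl)cyclohex-2-en-1-ol
Product: 10 (5S)-3-{[(4-methoxybenzyl)oxy]methyl}-2-methyl-5-(2-methyl-1,3-dioxolan-2-yl)cyclohex-2-en-1-one
Conditions: pyridinium chlorochromate (C5H5NH)[CrO3Cl], Celite, CH2Cl2, rt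
Reagents that add atoms: pyridinium chlorochromate, [O-][Cr](=O)(=O)Cl.c1cc[nH+]cc1
Why: Dauben–Babler oxidative 1,3-transposition of the tertiary allylic alcohol (chromate ester, [3,3] shift, oxidation) should move the carbonyl to the former C3 of carvone, which puts the stereocentre next to the new α′ position.

Step 6
Reactants: 10 (5S)-3-{[(4-methoxybenzyl)oxy]methyl}-2-methyl-5-(2-methyl-1,3-dioxolan-2-yl)cyclohex-2-en-1-one; 11 methyl acrylate
Product: 13 bicyclic keto ester (bicyclo[2.2.2]octan-1-one; C4-CO2Me and C2′-(2-methyl-1,3-dioxolan-2-yl) both syn to the ketone bridge; C5-CH2OPMB; C10-H/CH3 epimers), via lithium dienolate 12 (not isolated)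
Conditions: LiN(i-Pr)2, THF, −78 °C; then 11, −78 °C to rt; then H2O
Reagents that add atoms: none
Why: Kinetic α′-deprotonation followed by the double Michael bicycloannulation (addition anti to the dioxolanyl group, then closure of the ester enolate onto the enone β-carbon) should build the bicyclo[2.2.2]octanone, setting C2, the quaternary bridgehead C5 and the C2′ side chain syn to the ketone bridge, with the ester syn to that bridge through a chelated endo closure.

Step 7
Reactants: 13 bicyclic keto ester; 14 allyl bromide
Product: 16 C10-allyl keto ester (as 13; C10 bears CH3 syn to the C3–C4 bridge and allyl syn to the C1′–C2′ bridge), via lithium enolate 15 (not isolated)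
Conditions: LiN(i-Pr)2, THF, −78 °C; then 14, DMPU, −78 to 0 °C
Reagents that add atoms: none
Why: The ketone can enolise only toward C10 (C2 is a bridgehead), and because the C4 ester is 1,3-syn to C10 it shields the face turned to the C3–C4 bridge more strongly than the remote C2′ side chain shields the other, so enolate C-allylation should set the quaternary C10 with allyl syn to the C1′–C2′ bridge.

Step 8
Reactants: 16 C10-allyl keto ester
Product: 18 C4 hydroxy ester (C4 bears OH and CO2Me; configuration at C4 of no consequence), via potassium ester enolate 17 (not isolated)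
Conditions: KN(SiMe3)2, THF, −78 °C; then 2-(phenylsulfonyl)-3-phenyloxaziridine, −78 °C; then H2O
Reagents that add atoms: 2-(phenylsulfonyl)-3-phenyloxaziridine, O=S(=O)(c1ccccc1)N1OC1c1ccccc1
Why: With the ketone now unable to enolise, the ester enolate is the only one available, and Davis hydroxylation should install the C4 hydroxyl needed to excise the ester carbon.

Step 9
Reactants: 18 C4 hydroxy ester
Product: 19 C4 hydroxy acid
Conditions: LiOH, THF/MeOH/H2O, 50 °C; then 1 M HCl to pH 4, 0 °C
Reagents that add atoms: lithium hydroxide, [Li+].[OH-]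
Why: Saponification by acyl–oxygen cleavage should free the α-hydroxy acid without loss of the dioxolane, since the medium stays basic until a brief cold acidification.

Step 10
Reactants: 19 C4 hydroxy acid
Product: 20 C1,C4-diketone (C4 ketone next to the quaternary C5)
Conditions: Pb(OAc)4, pyridine, CH2Cl2, 0 °C
Reagents that add atoms: none
Why: Oxidative decarboxylation of the α-hydroxy acid by Pb(OAc)4 (glycol-type cleavage) should expel CO2 and leave the C4 ketone as the handle for the alkene bridge.

Step 11
Reactants: 20 C1,C4-diketone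
Product: 21 C3=C4 enol triflate (OTf on C4)
Conditions: KN(SiMe3)2, PhNTf2, THF, −78 to 0 °C
Reagents that add atoms: N-phenylbis(trifluoromethanesulfonimide), FC(F)(F)S(=O)(=O)N(c1ccccc1)S(=O)(=O)C(F)(F)F
Why: The C4 ketone can enolise only toward C3 and the C1 ketone not at all, so enolate O-triflation should give a single enol triflate.

Step 12
Reactants: 21 C3=C4 enol triflate
Product: 22 bicyclo[2.2.2]octenone PMB ether (C3=C4 with C15 methyl on C4; C5-CH2OPMB; C10 methyl and allyl; C2′ dioxolanyl side chain)
Conditions: MeZnCl, Pd(PPh3)4 (5 mol %), THF, 50 °C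
Reagents that add atoms: methylzinc chloride, C[Zn]Cl
Why: Negishi coupling of the enol triflate with a methylzinc reagent, which tolerates the hindered ketone, should install C15 and fix the trisubstituted alkene between C3 and C4.

Step 13
Reactants: 22 bicyclo[2.2.2]octenone PMB ether
Product: 23 C6 primary alcohol (C5-CH2OH)
Conditions: DDQ, CH2Cl2/pH 7 buffer, 0 °C to rt
Reagents that add atoms: none
Why: Oxidative cleavage of the 4-methoxybenzyl ether by DDQ should release the neopentyl alcohol without acid, so the dioxolane and both alkenes survive.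

Step 14
Reactants: 23 C6 primary alcohol
Product: 24 C6 aldehyde (C5-CHO)
Conditions: Dess–Martin periodinane, pyridine, CH2Cl2, 0 °C to rt
Reagents that add atoms: none
Why: Dess–Martin oxidation should give the aldehyde, which cannot enolise because C5 is quaternary.

Step 15
Reactants: 24 C6 aldehyde
Product: 25 C6 vinyl carbinol (C5-CH(OH)CH=CH2; both C6 epimers)
Conditions: CH2=CHMgBr, THF, −78 °C; then H2O
Reagents that add atoms: vinylmagnesium bromide, C=C[Mg]Br
Why: Grignard addition should occur at the aldehyde and not at the far more hindered C1 ketone, bringing in C7; both C6 epimers are carried on because that centre is reset in steps 17 and 18.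

Step 16
Reactants: 25 C6 vinyl carbinol
Product: 26 ring B cyclohexenol (C6-OH epimers; C7=C8)
Conditions: second-generation Grubbs catalyst (H2IMes)(PCy3)Cl2Ru=CHPh (5 mol %), CH2Cl2, 40 °C
Reagents that add atoms: none
Why: Ring-closing metathesis of the two monosubstituted alkenes should close ring B as a cyclohexene with the C7=C8 double bond, the trisubstituted bridge alkene being too hindered to take part.

Step 17
Reactants: 26 ring B cyclohexenol
Product: 27 ring B enone (C6 ketone conjugated with C7=C8)
Conditions: Dess–Martin periodinane, pyridine, CH2Cl2, rt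
Reagents that add atoms: none
Why: Dess–Martin oxidation should converge both allylic alcohol epimers on one enone.

Step 18
Reactants: 27 ring B enone
Product: 28 ring B allylic alcohol (C6-OH axial, syn to the C14 methyl and anti to C1′)
Conditions: NaBH4, CeCl3·7H2O, MeOH, −78 to −20 °C
Reagents that add atoms: none
Why: Luche 1,2-reduction should deliver hydride to C6 from the face opposite the axial C14 methyl on C10, as in the reduction of 6-oxo steroids, giving the axial alcohol that the lactone oxygen requires.

Step 19
Reactants: 28 ring B allylic alcohol; 29 ethyl (Z)-prop-1-enyl ether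
Product: 30 mixed bromoacetal C6–O–CH(OEt)–CHBr–CH3 (epimers at the acetal carbon and at CHBr used together; one shown)
Conditions: NBS, CH2Cl2, −40 to 0 °C
Reagents that add atoms: N-bromosuccinimide, O=C1CCC(=O)N1Br
Why: Bromoalkoxylation of the electron-rich enol ether (bromonium ion, then capture by the C6 hydroxyl) should give the mixed bromoacetal, whose two new centres are both erased later.

Step 20
Reactants: 30 mixed bromoacetal
Product: 31 cis-fused ethyl lactol ether (2-ethoxytetrahydrofuran ring C6–O–C12H(OEt)–C11H(CH3)–C7 on ring B; C11 and C12 epimers)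
Conditions: Bu3SnH (1.3 equiv, syringe pump), AIBN (cat.), benzene, 80 °C, 0.01 M
Reagents that add atoms: none
Why: The tributyltin radical abstracts bromine to give the secondary C11 radical, which adds to C7 of the C7=C8 alkene, and the resulting C8 radical takes hydrogen from Bu3SnH and carries the chain. This is a Ueno–Stork haloacetal cyclisation, the standard radical route from cyclic allylic alcohols to cis-fused γ-lactone precursors. The tetrahydrofuran acetal ring closes in the 5-exo-trig mode. C7 is controlled by the tether: the radical hangs from the C6 oxygen through one acetal carbon, so it can reach C7 only on the oxygen-bearing face and the ring fusion must be cis, whereas C11 forms as an epimer mixture that is corrected in the last step. The step needs ring closure to outrun direct reduction and attack elsewhere; high dilution with slow stannane addition secures the first, and the quaternary C5 together with the hindered, remote C3=C4 alkene leaves C7 as the only acceptor within reach.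

Step 21
Reactants: 31 cis-fused ethyl lactol ether
Product: 33 keto lactone (C2′ acetyl; γ-lactone C12=O; C11 epimers), via keto lactol 32 (not isolated)
Conditions: CrO3, H2SO4, H2O, acetone, 0 °C to rt
Reagents that add atoms: water, O
Why: Aqueous acid should hydrolyse both the ethyl acetal and the dioxolane, and hexavalent chromium should oxidise the resulting lactol to the γ-lactone in the same pot (Jones oxidation of a cyclic acetal), the C1 ketone and the C3=C4 alkene being inert.

Step 22
Reactants: 33 keto lactone
Product: 34 vinyl triflate (C2′–C(OTf)=CH2; C11 epimers)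
Conditions: KN(SiMe3)2 added to 33 and PhNTf2, THF, −78 °C
Reagents that add atoms: N-phenylbis(trifluoromethanesulfonimide), FC(F)(F)S(=O)(=O)N(c1ccccc1)S(=O)(=O)C(F)(F)F
Why: Kinetic deprotonation of the methyl ketone at CH3 (not at the hindered C2′ methine or the less acidic lactone) with the triflating agent already present should trap the terminal enolate as the vinyl triflate before it can add to the nearby C1 ketone.

Step 23
Reactants: 34 vinyl triflate; 35 5-bromo-2-methylpent-2-ene
Product: 37 C11 epimer mixture of the target (full side chain C3′(=CH2)CH2CH2CH=C(CH3)2), via homoprenylzinc bromide 36 (not isolated)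
Conditions: 35, Zn dust, LiCl, THF, 40 °C; then 34, Pd(PPh3)4 (5 mol %), THF, rt to 50 °C
Reagents that add atoms: none
Why: Negishi coupling of the vinyl triflate with the primary alkylzinc made by zinc insertion into the bromide should attach the 4-methylpent-3-enyl chain and complete the 1,1-disubstituted alkene without touching the ketone or the lactone.

Step 24
Reactants: 37 C11 epimer mixture of the target
Product: 38 target CNP0385704.2
Conditions: DBU, toluene, 80 °C
Reagents that add atoms: none
Why: Base-mediated equilibration through the lactone enolate, the only enolisable position left, should converge on the more stable C11 epimer with the methyl group on the convex face of the cis-fused lactone (trans to C8), which is the target configuration.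

**Compound list**

1 | (R)-carvone, (5R)-2-methyl-5-(prop-1-en-2-yl)cyclohex-2-en-1-one | CC1=CC[C@H](CC1=O)C(C)=C | starting material
2 | isopropenyl ozonide of 1 (1,2,4-trioxolane; epimers at the ring carbon) | CC1=CC[C@H](CC1=O)C2(C)OCOO2 | intermediate (not isolated)
3 | (5R)-5-acetyl-2-methylcyclohex-2-en-1-one | CC1=CC[C@H](CC1=O)C(C)=O | intermediate
4 | (5R)-2-methyl-5-(2-methyl-1,3-dioxolan-2-yl)cyclohex-2-en-1-one | CC1=CC[C@H](CC1=O)C2(C)OCCO2 | intermediate
5 | (tributylstannyl)methanol | CCCC[Sn](CCCC)(CCCC)CO | starting material
6 | 4-methoxybenzyl chloride | COc1ccc(CCl)cc1 | starting material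
7 | tributyl{[(4-methoxybenzyl)oxy]methyl}stannane | CCCC[Sn](CCCC)(CCCC)COCc1ccc(OC)cc1 | intermediate
8 | {[(4-methoxybenzyl)oxy]methyl}lithium | [Li]COCc1ccc(OC)cc1 | intermediate (not isolated)
9 | (5R)-1-{[(4-methoxybenzyl)oxy]methyl}-2-methyl-5-(2-methyl-1,3-dioxolan-2-yl)cyclohex-2-en-1-ol (C1 epimers) | CC1=CC[C@H](CC1(O)COCc2ccc(OC)cc2)C3(C)OCCO3 | intermediate
10 | (5S)-3-{[(4-methoxybenzyl)oxy]methyl}-2-methyl-5-(2-methyl-1,3-dioxolan-2-yl)cyclohex-2-en-1-one | CC1=C(COCc2ccc(OC)cc2)C[C@@H](CC1=O)C3(C)OCCO3 | intermediate
11 | methyl acrylate | C=CC(=O)OC | starting material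
12 | lithium cross-conjugated dienolate of 10 | CC1=C(COCc2ccc(OC)cc2)C[C@@H](C=C1O[Li])C3(C)OCCO3 | intermediate (not isolated)
13 | bicyclic keto ester (C1 ketone; C4-CO2Me and C2′-dioxolanyl syn to the ketone bridge; C5-CH2OPMB; C10-H/CH3 epimers) | CC1(OCCO1)[C@H]2C[C@]3(COCc4ccc(OC)cc4)[C@@H](C(=O)OC)C[C@H]2C(=O)C3C | intermediate
14 | allyl bromide | C=CCBr | starting material
15 | lithium C1/C10 enolate of 13 | CC1(OCCO1)[C@H]2C[C@]3(COCc4ccc(OC)cc4)[C@@H](C(=O)OC)C[C@H]2C(O[Li])=C3C | intermediate (not isolated)
16 | C10-allyl keto ester (CH3 syn to the C3–C4 bridge, allyl syn to the C1′–C2′ bridge) | CC1(OCCO1)[C@H]2C[C@]3(COCc4ccc(OC)cc4)[C@@H](C(=O)OC)C[C@H]2C(=O)[C@]3(C)CC=C | intermediate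
17 | potassium ester enolate of 16 | CC1(OCCO1)[C@H]2C[C@]3(COCc4ccc(OC)cc4)C(=C(OC)O[K])C[C@H]2C(=O)[C@]3(C)CC=C | intermediate (not isolated)
18 | C4 hydroxy ester (C4 epimers of no consequence) | CC1(OCCO1)[C@H]2C[C@]3(COCc4ccc(OC)cc4)C(O)(C(=O)OC)C[C@H]2C(=O)[C@]3(C)CC=C | intermediate
19 | C4 hydroxy acid | CC1(OCCO1)[C@H]2C[C@]3(COCc4ccc(OC)cc4)C(O)(C(=O)O)C[C@H]2C(=O)[C@]3(C)CC=C | intermediate
20 | C1,C4-diketone | CC1(OCCO1)[C@H]2C[C@]3(COCc4ccc(OC)cc4)C(=O)C[C@H]2C(=O)[C@]3(C)CC=C | intermediate
21 | C3=C4 enol triflate | CC1(OCCO1)[C@H]2C[C@]3(COCc4ccc(OC)cc4)C(OS(=O)(=O)C(F)(F)F)=C[C@H]2C(=O)[C@]3(C)CC=C | intermediate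
22 | bicyclo[2.2.2]octenone PMB ether (C3=C4, C15 on C4) | CC1(OCCO1)[C@H]2C[C@]3(COCc4ccc(OC)cc4)C(C)=C[C@H]2C(=O)[C@]3(C)CC=C | intermediate
23 | C6 primary alcohol | CC1(OCCO1)[C@H]2C[C@]3(CO)C(C)=C[C@H]2C(=O)[C@]3(C)CC=C | intermediate
24 | C6 aldehyde | CC1(OCCO1)[C@H]2C[C@]3(C=O)C(C)=C[C@H]2C(=O)[C@]3(C)CC=C | intermediate
25 | C6 vinyl carbinol (C6 epimers) | CC1(OCCO1)[C@H]2C[C@]3(C(O)C=C)C(C)=C[C@H]2C(=O)[C@]3(C)CC=C | intermediate
26 | ring B cyclohexenol (C6 epimers; C7=C8) | CC1(OCCO1)[C@H]2C[C@]34C(C)=C[C@H]2C(=O)[C@]3(C)CC=CC4O | intermediate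
27 | ring B enone (C6 ketone; C7=C8) | CC1(OCCO1)[C@H]2C[C@]34C(C)=C[C@H]2C(=O)[C@]3(C)CC=CC4=O | intermediate
28 | ring B allylic alcohol (C6-OH syn to C14) | CC1(OCCO1)[C@H]2C[C@]34C(C)=C[C@H]2C(=O)[C@]3(C)CC=C[C@H]4O | intermediate
29 | ethyl (Z)-prop-1-enyl ether | C/C=C\OCC | starting material
30 | mixed bromoacetal (acetal and bromide epimers used together; one shown) | CC1(OCCO1)[C@H]2C[C@]34C(C)=C[C@H]2C(=O)[C@]3(C)CC=C[C@H]4O[C@@H](OCC)[C@@H](C)Br | intermediate
31 | cis-fused ethyl lactol ether (C11 and C12 epimers) | CC1(OCCO1)[C@H]2C[C@]34C(C)=C[C@H]2C(=O)[C@]3(C)CC[C@H]5C(C)C(OCC)O[C@@H]45 | intermediate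
32 | keto lactol (C11 and C12 epimers) | CC(=O)[C@H]1C[C@]23C(C)=C[C@H]1C(=O)[C@]2(C)CC[C@H]4C(C)C(O)O[C@@H]34 | intermediate (not isolated)
33 | keto lactone (C11 epimers) | CC(=O)[C@H]1C[C@]23C(C)=C[C@H]1C(=O)[C@]2(C)CC[C@H]4C(C)C(=O)O[C@@H]34 | intermediate
34 | vinyl triflate (C11 epimers) | C=C(OS(=O)(=O)C(F)(F)F)[C@H]1C[C@]23C(C)=C[C@H]1C(=O)[C@]2(C)CC[C@H]4C(C)C(=O)O[C@@H]34 | intermediate
35 | 5-bromo-2-methylpent-2-ene | CC(C)=CCCBr | starting material
36 | (4-methylpent-3-en-1-yl)zinc bromide | CC(C)=CCC[Zn]Br | intermediate (not isolated)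
37 | C11 epimer mixture of the target | C=C(CCC=C(C)C)[C@H]1C[C@]23C(C)=C[C@H]1C(=O)[C@]2(C)CC[C@H]4C(C)C(=O)O[C@@H]34 | intermediate
38 | CNP0385704.2 | C=C(CCC=C(C)C)[C@H]1C[C@]23C(C)=C[C@H]1C(=O)[C@]2(C)CC[C@H]1[C@H](C)C(=O)O[C@H]13 | target

**Step count.** 24 steps in total. The longest linear sequence is 23 steps from (R)-carvone (steps 1, 2 and 4–24); step 3 is the one-step preparation of the stannane.

**Steps most likely to fail**

Step 20. What may go wrong: hydrogen transfer from the stannane to the C11 radical before it closes onto C7, or loss of the acid-sensitive acetal under the thermal conditions. The fallback forms the same C7–C11 bond by enolate chemistry and sets out from enone 27. Conjugate reduction with LiBH(s-Bu)3 at −78 °C and trapping of the resulting enolate with methyl bromoacetate should give the C7-alkylated C6 ketone F1, with the side chain equatorial after equilibration. NaBH4 reduction from the face opposite C14, followed by spontaneous lactonisation, should give the cis-fused nor-methyl lactone F2. Methylation of its lithium enolate (LiN(i-Pr)2, MeI) on the convex face should give the 11-methyl ketal lactone F3. Dilute HCl in THF then removes the dioxolane, and the route is rejoined at 33 as its epimer with the target configuration at C11.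

Step 7. What may go wrong: slow carbon alkylation at a fully substituted, flanked enolate carbon, so that O-allylation or recovered ketone dominates. The fallback replaces direct alkylation by O-acylation and a palladium-mediated C–C bond formation. From 13, KN(SiMe3)2 and allyl chloroformate should give the allyl enol carbonate F4. Pd(PPh3)4 in THF should then bring about decarboxylative Tsuji allylation, the enolate attacking the π-allyl complex of divalent palladium on the same open face, and the route is rejoined at 16.

Step 6. What may go wrong: stalling after the first conjugate addition, because the second addition has to create the quaternary bridgehead C5, or anionic polymerisation of the acrylate. The fallback is pericyclic and not anionic. From 10, LiN(i-Pr)2 and t-BuMe2SiCl should give the silyl dienol ether F5. A thermal Diels–Alder reaction with methyl acrylate (toluene, 110 °C) should give the bicyclic silyl enol ether F6 with the same regiochemistry, the addition anti to the dioxolanyl group and an endo ester. Bu4NF with AcOH should then release ketone 13.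

**Further compounds**

F1 | step 20 | C7-(methoxycarbonylmethyl) C6 ketone with saturated ring B (side chain equatorial) | CC1(OCCO1)[C@H]2C[C@]34C(C)=C[C@H]2C(=O)[C@]3(C)CC[C@@H](CC(=O)OC)C4=O
F2 | step 20 | cis-fused nor-methyl lactone with the dioxolane retained | CC1(OCCO1)[C@H]2C[C@]34C(C)=C[C@H]2C(=O)[C@]3(C)CC[C@H]5CC(=O)O[C@@H]45
F3 | step 20 | 11-methyl ketal lactone (C11 as in the target) | CC1(OCCO1)[C@H]2C[C@]34C(C)=C[C@H]2C(=O)[C@]3(C)CC[C@H]5[C@H](C)C(=O)O[C@@H]45
F4 | step 7 | allyl enol carbonate of 13 | CC1(OCCO1)[C@H]2C[C@]3(COCc4ccc(OC)cc4)[C@@H](C(=O)OC)C[C@H]2C(OC(=O)OCC=C)=C3C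
F5 | step 6 | tert-butyldimethylsilyl dienol ether of 10 | CC1=C(COCc2ccc(OC)cc2)C[C@@H](C=C1O[Si](C)(C)C(C)(C)C)C3(C)OCCO3
F6 | step 6 | bicyclic silyl enol ether (Diels–Alder adduct, endo ester) | CC1(OCCO1)[C@H]2C[C@]3(COCc4ccc(OC)cc4)[C@@H](C(=O)OC)C[C@H]2C(O[Si](C)(C)C(C)(C)C)=C3C
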